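**Assumption:** (R)-2-(2,2-dimethyl-1,3-dioxolan-4-yl)ethanol (the acetonide of (R)-butane-1,2,4-triol, made from D-malic acid) is taken as a commercial chiral starting material.

## Retrosynthetic overview

1. Violacene (17) ⇐ BrCl addition to the exocyclic alkene of allylic chloride 16 ⇐ SN2 chlorination of allylic alcohol 15.
2. 15 ⇐ enone 12 (conjugate hydrosilylation, Rubottom oxidation, methylenation) ⇐ allylic oxidation of cyclohexene 11; the (E)-chlorovinyl group comes from a Takai olefination.
3. The only ring is formed in one step: Ireland–Claisen rearrangement of the silyl ketene acetal of δ-lactone 7 (lactone → carbocycle), a [3,3] shift that makes the C1–C2 bond and sets both the quaternary C–Me centre and the adjacent C–Cl centre.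
4. Lactone 7 ⇐ acetonide alcohol 1 + tert-butyl propanoate 3; its single bought stereocentre is transferred in the rearrangement and all later centres follow by substrate control.

## Route

**Step 1**
Reactants: 1, (R)-2-(2,2-dimethyl-1,3-dioxolan-4-yl)ethanol
Product: 2, (R)-4-(2-iodoethyl)-2,2-dimethyl-1,3-dioxolane
Conditions: I2, PPh3, imidazole, CH2Cl2, 0 °C → rt
Reagents that add atoms: iodine, II
Why: Appel-type iodination of the primary alcohol; the stereocentre is not touched.

**Step 2**
Reactants: 2; 3, tert-butyl propanoate
Product: 4, tert-butyl (2RS)-4-[(4R)-2,2-dimethyl-1,3-dioxolan-4-yl]-2-methylbutanoate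
Conditions: LDA, THF, −78 °C; then 2, DMPU, −78 → −20 °C
Reagents that add atoms: none (both fragments are numbered reactants)
Why: Ester enolate alkylation with a primary iodide; the new α-centre is a mixture, which does not matter because it is planarised in step 6.

**Step 3**
Reactants: 4
Product: 5, (3RS,6R)-6-(hydroxymethyl)-3-methyloxan-2-one
Conditions: TFA/H2O (9:1), rt; concentrate; then cat. p-TsOH, PhMe, 80 °C
Reagents that add atoms: none
Why: Acidolysis of the acetonide and tert-butyl ester, then lactonisation through the secondary hydroxyl (six-membered ring preferred); the C–O bond at the stereocentre is not broken, so configuration is retained.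

**Step 4**
Reactants: 5
Product: 6, (2R,5RS)-5-methyl-6-oxooxane-2-carbaldehyde
Conditions: Dess–Martin periodinane, NaHCO3, CH2Cl2, 0 °C; used crude
Reagents that add atoms: none
Why: Buffered, non-basic oxidation of the primary alcohol avoids epimerising the α-acyloxy aldehyde.

**Step 5**
Reactants: 6
Product: 7, (3RS,6R)-6-[(E)-2-chloroethenyl]-3-methyloxan-2-one
Conditions: CrCl2, CHCl3, THF, 65 °C
Reagents that add atoms: chloroform, ClC(Cl)Cl
Why: Takai olefination gives the (E)-vinyl chloride selectively and leaves the lactone alone.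

**Step 6 (key step)**
Reactants: 7
Product: 8, tert-butyldimethylsilyl (1R,2R)-2-chloro-1-methylcyclohex-3-ene-1-carboxylate (Cl cis to the ester)
Conditions: LDA (1.1 equiv) added to 7 + TBSCl/HMPA, THF, −78 °C → rt; then PhMe, 110 °C; used crude
Reagents that add atoms: tert-butyldimethylsilyl chloride, CC(C)(C)[Si](C)(C)Cl
Why: Ireland–Claisen rearrangement of the cyclic silyl ketene acetal, with in-situ silylation so the base does not attack the vinyl chloride. The ring forces a boat transition state, so the C6–O stereocentre is transferred suprafacially to the new quaternary carbon, and the (E)-chlorovinyl terminus places Cl cis to the carboxylate; (6R) gives (1R,2R).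

**Step 7**
Reactants: 8
Product: 9, [(1R,2R)-2-chloro-1-methylcyclohex-3-en-1-yl]methanol
Conditions: DIBAL-H (3 equiv), CH2Cl2, −78 → 0 °C
Reagents that add atoms: none
Why: Hydride reduction of the silyl ester avoids a free carboxylate, which could displace the allylic chloride; low temperature spares the C–Cl bond.

**Step 8**
Reactants: 9
Product: 10, (1R,2R)-2-chloro-1-methylcyclohex-3-ene-1-carbaldehyde
Conditions: Dess–Martin periodinane, NaHCO3, CH2Cl2, 0 °C
Reagents that add atoms: none
Why: Mild oxidation; the aldehyde has no α-hydrogen, so it cannot epimerise or lose HCl.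

**Step 9**
Reactants: 10
Product: 11, (3R,4R)-3-chloro-4-[(E)-2-chloroethenyl]-4-methylcyclohex-1-ene
Conditions: CrCl2, CHCl3, THF (no iodide, no dipolar cosolvent), 65 °C, stopped at full conversion of 10
Reagents that add atoms: chloroform, ClC(Cl)Cl
Why: Takai olefination of the hindered aldehyde installs the (E)-chlorovinyl group; in neat THF without iodide, Cr(II) reduces a hindered secondary allylic chloride only slowly.

**Step 10**
Reactants: 11
Product: 12, (4R,5R)-4-chloro-5-[(E)-2-chloroethenyl]-5-methylcyclohex-2-en-1-one
Conditions: CrO3, 3,5-dimethylpyrazole, CH2Cl2, −20 °C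
Reagents that add atoms: chromium trioxide (oxygen source), O=[Cr](=O)=O
Why: Allylic oxidation at the only allylic CH2; the other allylic position is the deactivated CHCl and the chlorovinyl group has no allylic hydrogen.

**Step 11**
Reactants: 12
Product: 13, triethyl{[(4R,5R)-4-chloro-5-[(E)-2-chloroethenyl]-5-methylcyclohex-1-en-1-yl]oxy}silane
Conditions: Et3SiH, RhCl(PPh3)3 (2 mol %), PhH, 50 °C
Reagents that add atoms: triethylsilane, CC[SiH](CC)CC
Why: Rh-catalysed 1,4-hydrosilylation gives a regiodefined silyl enol ether under neutral conditions, so no free enolate is formed that could displace the γ-chloride.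

**Step 12**
Reactants: 13
Product: 14, (2R,4R,5R)-4-chloro-5-[(E)-2-chloroethenyl]-5-methyl-2-[(triethylsilyl)oxy]cyclohexan-1-one (OSi trans to the ring Cl and to the chlorovinyl group)
Conditions: mCPBA, NaHCO3, CH2Cl2, −20 → 0 °C
Reagents that add atoms: mCPBA, OOC(=O)c1cccc(Cl)c1
Why: Rubottom oxidation; the peracid attacks the enol ether on the face opposite the pseudo-axial chlorovinyl group and the ring C–Cl, and silyl migration gives the α-silyloxy ketone.

**Step 13**
Reactants: 14
Product: 15, (1R,4R,5R)-5-chloro-4-[(E)-2-chloroethenyl]-4-methyl-2-methylidenecyclohexan-1-ol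
Conditions: Zn, CH2Br2, TiCl4, THF, 0 °C → rt; then 1 M HCl workup
Reagents that add atoms: dibromomethane, BrCBr
Why: Lombardo methylenation is non-basic, so the α-oxygenated ketone neither epimerises nor enolises toward the γ-chloride; the acidic workup removes the triethylsilyl group.

**Step 14**
Reactants: 15
Product: 16, (1R,2R,5S)-1,5-dichloro-2-[(E)-2-chloroethenyl]-2-methyl-4-methylidenecyclohexane
Conditions: PPh3, Cl3CCOCCl3, CH2Cl2, −20 → 0 °C
Reagents that add atoms: hexachloroacetone (Cl source), ClC(Cl)(Cl)C(=O)C(Cl)(Cl)Cl
Why: Hexachloroacetone/PPh3 converts allylic alcohols to chlorides by SN2 with inversion and little allylic transposition. The axial "down" alcohol becomes the equatorial "up" chloride, 1,3-cis to the other ring chloride.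

**Step 15**
Reactants: 16
Product: 17, violacene, (1R,2S,4R,5R)-1-(bromomethyl)-1,2,4-trichloro-5-[(E)-2-chloroethenyl]-5-methylcyclohexane
Conditions: tetrabutylammonium dichlorobromate (Bu4N+ BrCl2−), CH2Cl2, −78 → −30 °C
Reagents that add atoms: bromine monochloride, ClBr, delivered from tetrabutylammonium dichlorobromate (drawn as its Bu4NCl·BrCl components: CCCC[N+](CCCC)(CCCC)CCCC.[Cl-].ClBr)
Why: Anti, Markovnikov bromochlorination of the 1,1-disubstituted alkene; the chlorovinyl group is deactivated. The bromonium forms on the equatorial side, away from the axial chlorovinyl group, and chloride opens it at the tertiary carbon by axial attack. This leaves CH2Br equatorial and the new Cl cis to the neighbouring chloride.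

## Compound list

1 | (R)-2-(2,2-dimethyl-1,3-dioxolan-4-yl)ethanol | CC1(C)OC[C@@H](CCO)O1 | starting material
2 | (R)-4-(2-iodoethyl)-2,2-dimethyl-1,3-dioxolane | CC1(C)OC[C@@H](CCI)O1 | intermediate
3 | tert-butyl propanoate | CCC(=O)OC(C)(C)C | starting material
4 | tert-butyl (2RS)-4-[(4R)-2,2-dimethyl-1,3-dioxolan-4-yl]-2-methylbutanoate | CC(CC[C@@H]1COC(C)(C)O1)C(=O)OC(C)(C)C | intermediate
5 | (3RS,6R)-6-(hydroxymethyl)-3-methyloxan-2-one | CC1CC[C@H](CO)OC1=O | intermediate
6 | (2R,5RS)-5-methyl-6-oxooxane-2-carbaldehyde | CC1CC[C@H](C=O)OC1=O | intermediate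
7 | (3RS,6R)-6-[(E)-2-chloroethenyl]-3-methyloxan-2-one | CC1CC[C@H](/C=C/Cl)OC1=O | intermediate
8 | tert-butyldimethylsilyl (1R,2R)-2-chloro-1-methylcyclohex-3-ene-1-carboxylate | C[C@]1(C(=O)O[Si](C)(C)C(C)(C)C)CCC=C[C@H]1Cl | intermediate
9 | [(1R,2R)-2-chloro-1-methylcyclohex-3-en-1-yl]methanol | C[C@]1(CO)CCC=C[C@H]1Cl | intermediate
10 | (1R,2R)-2-chloro-1-methylcyclohex-3-ene-1-carbaldehyde | C[C@]1(C=O)CCC=C[C@H]1Cl | intermediate
11 | (3R,4R)-3-chloro-4-[(E)-2-chloroethenyl]-4-methylcyclohex-1-ene | C[C@]1(/C=C/Cl)CCC=C[C@H]1Cl | intermediate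
12 | (4R,5R)-4-chloro-5-[(E)-2-chloroethenyl]-5-methylcyclohex-2-en-1-one | C[C@]1(/C=C/Cl)CC(=O)C=C[C@H]1Cl | intermediate
13 | triethyl{[(4R,5R)-4-chloro-5-[(E)-2-chloroethenyl]-5-methylcyclohex-1-en-1-yl]oxy}silane | C[C@]1(/C=C/Cl)CC(O[Si](CC)(CC)CC)=CC[C@H]1Cl | intermediate
14 | (2R,4R,5R)-4-chloro-5-[(E)-2-chloroethenyl]-5-methyl-2-[(triethylsilyl)oxy]cyclohexan-1-one | C[C@]1(/C=C/Cl)CC(=O)[C@H](O[Si](CC)(CC)CC)C[C@H]1Cl | intermediate
15 | (1R,4R,5R)-5-chloro-4-[(E)-2-chloroethenyl]-4-methyl-2-methylidenecyclohexan-1-ol | C[C@]1(/C=C/Cl)CC(=C)[C@H](O)C[C@H]1Cl | intermediate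
16 | (1R,2R,5S)-1,5-dichloro-2-[(E)-2-chloroethenyl]-2-methyl-4-methylidenecyclohexane | C[C@]1(/C=C/Cl)CC(=C)[C@@H](Cl)C[C@H]1Cl | intermediate
17 | violacene, (1R,2S,4R,5R)-1-(bromomethyl)-1,2,4-trichloro-5-[(E)-2-chloroethenyl]-5-methylcyclohexane | C[C@]1(/C=C/Cl)C[C@](Cl)(CBr)[C@@H](Cl)C[C@H]1Cl | target

## Step count and risks

Total steps: 15. Longest linear sequence: 15 (fully linear from 1).

Three steps most likely to fail:

1. **Step 6, Ireland–Claisen rearrangement of the lactone ketene acetal.** The boat transition state is strained, the chloro-substituted terminus slows the shift, and the allylic chloride product could lose HCl. Fallback: reduce lactone 7 to the lactol, dehydrate it to the 2-[(E)-2-chloroethenyl]-5-methyl-3,4-dihydro-2H-pyran, and run the thermal Claisen of that cyclic allyl vinyl ether. This gives aldehyde 10 directly with no enolate chemistry.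

2. **Step 9, Takai olefination beside an allylic chloride.** Cr(II) can reduce the secondary allylic chloride to an allylchromium species that adds to the aldehyde. Fallback: avoid chromium by converting 10 to the terminal alkyne (Ohira–Bestmann reagent, K2CO3, MeOH), then hydrozirconation with Cp2Zr(H)Cl and quenching with NCS to give the (E)-vinyl chloride 11.

3. **Step 15, bromochlorination.** The face of chloride delivery at the new tertiary centre, the Markovnikov preference next to an allylic C–Cl, and competition from the chlorovinyl alkene are not guaranteed. Fallback: epoxidise the exocyclic alkene of 16, open the epoxide with chloride at the tertiary carbon (TiCl4, inversion), and convert the resulting primary alcohol to the bromide with CBr4/PPh3.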